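In the summer run, target and substrate do not add up to the charge: at 2.50 h a leftover L of 10.1% is missing. At 0.500 h the leftover of 2.50% already stands above the 1.3% of target, though each reading scatters by 0.5 percentage points. So I take part of it to have left the substrate without passing through target.

- summer: substrate 0.40 M; reagent in the second phase 0.60 M; the very flask that is asked about, followed so far
- flask: substrate 0.40 M; reagent in the second phase 0.600 M; time 30 h; volume of the second phase over the first 0.25

- summer (time / h: target / %, substrate / %): 0.500: 1.3, 96.2; 1.00: 4.9, 90.7; 1.33: 7.3, 88.7; 2.00: 10.6, 82.3; 2.50: 12.3, 77.6

(readings scatter by 0.5 percentage points)

- in the second phase: reagent in the second phase; everything else is in the first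
- charges count per volume of the first phase; a concentration in a rate is the amount of a species over the volume of its own phase; every rate counts per litre of the first phase
- the numbers in the tables scatter by 0.5 percentage points (one standard deviation)
- the earlier runs hold the two phases in the same ratio of volumes as the flask asked about
- what has gone from substrate into another species counts as reacted, even if it can come back

* how much target there is at 30 h, in percent of the substrate charged
* part of the substrate charged that has reacted at 30 h

Follow one molecule that has left the substrate in the summer run. Its chance of standing as target, φ, defined as target over reacted substrate, reads 0.549 at 2.50 h.

The bench rule treats the substrate as pseudo-first-order. Its fall gives 0.101 h⁻¹, which leaves 4.77% at 30 h, and φ then gives 52.3% of target.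

The border of this rule is the ratio ρ of target to substrate. The last reading has ρ at 0.159, but the rule's own end has it at 11.0, so reagent there meets more target than substrate, and φ cannot be trusted to hold. I therefore commit to an estimate, not a bound: in this flask at 30 h, I expect target to fall short of φ times the reacted part, although the summer readings at 1.33 h and 2.00 h stand above that product. Watch ρ as it nears 1.

The forecast, a different reckoning from mine, gives 8% of target and 75% reacted, in the words “Its depletion would slow everything”.

The flask gives 28.1% of target with 74.6% reacted.

    reagent in the reaction phase ⇌ reagent in the second phase, rate k1*([reagent in the reaction phase] - [reagent in the second phase]/K1) per volume of the first phase (partition coefficient = 2.44, kL = 0.769 h⁻¹)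
    substrate + reagent in the reaction phase → target (k = 0.232 M⁻¹ h⁻¹)
    reagent in the reaction phase + target → over-reacted product (k = 0.272 M⁻¹ h⁻¹)
    substrate ⇌ dormant form (K = 0.250, k = 0.0441 h⁻¹)

At 30.0 h the flask holds 39.2% of over-reacted product, and ρ stands at 1.11. The reading φ times the reacted part gives 41.0%, which lies above the target found by 13 points. The neighbour charged with 0.68 M of substrate has 64.0% reacted, so φ gives it 35.1% against 30.1% found, at a ρ of 0.835.

All runs were computed for substances that don't exist, noise included.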